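Abbreviations: PMB = 4-methoxybenzyl, TBS = tert-butyldimethylsilyl, TIPS = triisopropylsilyl, TMS = trimethylsilyl. Ring A is numbered C1 (ketone), C2 (N-bearing), C3, C4 (carbinol), C5, C6 (oxirane carbons); the same numbers are used for the corresponding atoms of acyclic intermediates.

## Structural features

The target is a manumycin-type epoxyquinol. Ring A is a cyclohex-2-en-1-one with a cis-fused oxirane on C5–C6, an enamide nitrogen on C2 acylated by a (2E,4E)-5-cyclohexylpenta-2,4-dienoyl chain, and a quaternary C4 that carries a free tertiary hydroxyl and an all-E hepta-1,3,5-trienamide chain. That chain ends at the nitrogen of ring B, a 2-amino-3-hydroxycyclopent-2-en-1-one (the enol of a 2-acylamino-1,3-dione, a vinylogous acid). The only stereocentres are the three contiguous ring A carbons C4 (R), C5 (S) and C6 (R), with the C4 hydroxyl on the same face as the oxirane oxygen and the triene on the opposite face. Fragile elements are the epoxy ketone and enone (base, nucleophiles, reductants), the tertiary doubly allylic alcohol (acid, aromatisation), the two polyene amides (light, acid, radicals) and the acidic, metal-binding enol of ring B. The real difficulty is the quaternary C4 carbinol set correctly against the cis-oxirane inside an electrophilic, base-sensitive ring, together with late attachment of nitrogen at C2 and of both polyene chains. The key step exploits the fact that C1 is at once the ring ketone and the carboxyl carbon of a cis-glycidic acid (oxirane carbons C6 and C5), while C2=C3 is a cis alkene hanging from C4. An alkenyl anion at C2 can therefore acylate C1 and close ring A without touching any stereocentre.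

## Logic of the disconnections

**36 ⇒ 27 + 35.** The C(sp2)–C(sp2) single bond between the two-carbon unit on C4 and the four-carbon dienamide is cut (Stille). This is the most convergent cut of the triene and lets the acidic ring B arrive last under neutral conditions. The forward step needs an E-alkenylstannane next to a free tertiary alcohol and an epoxy enone that tolerates zerovalent palladium.

**27 ⇒ 26 ⇒ 25.** The C–Sn and C–H bonds across the C4 ethynyl group are removed, then the O–Si and C–Si bonds are restored. The silylalkyne is a small, inert stand-in for the alkenyl metal through all organometallic steps. The forward demand is regio- and syn-selective hydrostannation without reduction of the enone, and a desilylation mild enough for the epoxyquinol.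

**25 ⇒ 20 + 24, then 20 ⇒ 19.** The N–C2 bond is cut (copper-catalysed amidation of an alkenyl iodide) and the C2–I bond is traced back to C2–H. This removes the whole upper chain and the nitrogen and leaves a plain epoxy enone. The coupling needs base, so the C4 oxygen stays silylated until afterwards.

**19 ⇒ 16 (key).** The C1–C2 bond is cut. The ring opens to an acyclic cis-glycidic N-methoxy-N-methylamide with a Z-iodoalkene on C4. All three stereocentres are already present and none is created. The forward step needs halogen–lithium exchange to be faster than carbonyl attack and faster than silyl migration from the C4 oxygen to C2.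

**16 ⇒ 14 + 15, 14 ⇒ 13 ⇒ 12.** The amide C–N bond is cut and the C1 oxidation level is lowered to a PMB-protected hydroxymethyl group. An ether is used at C1 rather than an ester, because acyl migration between the two hydroxymethyl termini of a desymmetrised cis-epoxy diol would racemise it. The PMB group must leave without touching two silyl groups and the alkenyl iodide.

**12 ⇒ 11 ⇒ 10 ⇒ 9.** The Z-iodoalkene is traced to an iodoalkyne and that to a TMS-alkyne; the O–Si bond is cut. Two alkynes of different silyl size can be told apart chemically, so one becomes C2=C3 and the other stays as the side-chain precursor. A TBS ether replaces a smaller silyl ether on the C4 oxygen. That oxygen is 1,4 to the future carbanion, and a small silyl group would be prone to O→C migration.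

**9 ⇒ 7 + 8, then 7 ⇒ 6 ⇒ 4 + 5.** The two C4–C(sp) bonds are cut in turn. C4 becomes a ketone and then an aldehyde, so the C4 configuration depends only on the face of one ketone addition. That addition must be chelation-controlled by the adjacent oxirane oxygen. The silyl cap on the ynone avoids the acidic and Michael-prone terminal ynone.

**4 ⇒ 3 ⇒ 2 ⇒ 1.** The oxirane C–O bonds are cut (asymmetric epoxidation of a Z-allylic alcohol) and the monoether is traced to a symmetrical diol. C5 and C6 come from one reagent-controlled step on a four-carbon commodity. Z-allylic alcohols are slow, less selective substrates, which is the price.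

**24 ⇒ 23 ⇒ 21 + 22.** The amide C–N bond and the C4=C5 alkene of the upper chain are cut (aminolysis, vinylogous Horner–Wadsworth–Emmons). The forward demand is E-selectivity only.

**35 ⇒ 30 + 33 (through 34), 30 ⇒ 29 ⇒ 28, 33 ⇒ 32 ⇒ 31.** The amide bond of the lower fragment is cut; the bromodienoic acid comes from a five-carbon dialdehyde enolate and the aminoenol from a 1,3-dione by C-nitrosation and reduction. The amine is a poor nucleophile and needs an acid chloride.

## Other disconnections considered

**Alternative 1:** This cuts the C1–C5 bond of ring B (aminolevulinate numbering). In the forward step KOtBu would convert the N-acylated 5-aminolevulinate ester A2 into the stannyl dienamide A1 by attack of the N-bearing enolate on the ester, driven by formation of the stabilised diketonate.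
- In its favour: ring B and its amide come from a cheap amino acid ester in two operations, against three in the chosen plan (steps 22–24), and the weakly nucleophilic aminoenol 33 is never handled. On the economy of this fragment it is the better plan.
- In its favour: tin rather than bromine on the diene is sensible, since an alkenyl bromide would risk dehydrobromination under the alkoxide.
- Against it: it addresses ring B only and leaves ring A without a plan.
- Against it: it needs several equivalents of strong base on a dienamide (N–H deprotonation first, then competing enolisation on the other side of the ketone).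
- Against it: it reverses the coupling polarity, so ring A would have to be the alkenyl iodide A3, made from 27 by iododestannylation. That is one more step on the most valuable intermediate and cancels the saving.
- Comparison: mechanistically it is independent of the chosen key step and could be combined with it; overall it is equal in length and somewhat higher in risk.

**Alternative 2:** This cuts all four C–O bonds of a syn-bis-epoxide. In the forward step singlet oxygen would add across the diene termini of the silyloxy diene A5 on the face away from the C1 silyloxy group, and divalent cobalt tetraphenylporphyrin, Co(TPP), would then isomerise the O–O bond to give A4. O-desilylation at C1, oxidation and base-induced opening of the 3,4-oxirane would then give the epoxyquinol A6, with the C4 hydroxyl necessarily syn to the remaining oxirane.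
- In its favour: the syn relationship of C4–O and the C5–C6 oxirane is enforced by the suprafacial cycloaddition, not by a separate addition step.
- In its favour: one easily made carbinol centre controls everything and is then erased, and no organolithium is needed.
- In its favour: the enone stage would probably be reached in fewer steps than the thirteen of the chosen plan, so on step count it is the equal or the better.
- Against it: facial control rests on a single allylic silyloxy group.
- Against it: the ene reaction at the allylic methylene competes.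
- Against it: A5 is a dihydroarene with a leaving group and can aromatise.
- Against it: the cobalt step can divert to hydroxy ketones.
- Against it: A5 needs its own asymmetric entry.
- Comparison: both plans converge on the same ring A and share the endgame. The chosen plan is longer but sets each stereocentre in a separately controllable step.

**Alternative 3:** This cuts the C5–O and C6–O bonds on the achiral para-quinol A7, which would come in one step from p-benzoquinone A8 and the acetylide of 8. In the forward step tert-butyl hydroperoxide under a chiral N-anthracenylmethyl cinchonidinium or cinchoninium phase-transfer catalyst (the appropriate pseudoenantiomer) would epoxidise one of the two enantiotopic enones syn to the hydroxyl to give A6.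
- In its favour: all three stereocentres arise in one catalytic step from a symmetrical precursor, with no protecting groups on the ring. Two steps to A6 against thirteen to 19 is clearly the better step economy.
- Against it: enantiotopic-group selection and syn facial selection must both be high at once.
- Against it: phase-transfer epoxidation is best established for acyclic enones and is much less secure for cyclic dienones.
- Against it: a second epoxidation, racemic background reaction, and base-induced dienone–phenol or retro-addition pathways of A7 all compete.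
- Comparison: if the selectivity were attainable this plan would supersede the chosen one. The chosen plan is preferable only for the predictability of absolute and relative configuration. A6 would join the chosen route after O-silylation.

Key step: step 13

Remarks on the chemistry:
- The structures of 16 and 19 were checked atom by atom against the target. C4 S, C5 S, C6 R in 16–26 is the same spatial arrangement as 4R,5S,6R in 36; the C4 descriptor changes only because substituent ranks change.
- The sense of the asymmetric epoxidation is assigned from the tartrate rule for allylic alcohols: the natural L-(+)-ester gives the 2S,3R epoxy alcohol from Z-4-alkoxybut-2-en-1-ols, so the D-(−)-ester is used.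
- Compound 28 is taken to be a catalogue chemical; it is otherwise one step from pyridinium-1-sulfonate and KOH.

## Route

Step 1
Reactants: 1 (Z)-but-2-ene-1,4-diol
Product: 2 (Z)-4-[(4-methoxybenzyl)oxy]but-2-en-1-ol
Conditions: 1 (3 equiv), NaH (1 equiv), THF, 0 °C; PMBCl (1 equiv), n-Bu4NI (cat.), 0 °C → rt
Reagents that add atoms: 4-methoxybenzyl chloride, COc1ccc(CCl)cc1
Why: Williamson etherification of the mono-alkoxide; the excess of diol biases the statistics toward the monoether and the unreacted diol is removed with water.

Step 2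
Reactants: 2 (Z)-4-[(4-methoxybenzyl)oxy]but-2-en-1-ol
Product: 3 [(2R,3S)-3-{[(4-methoxybenzyl)oxy]methyl}oxiran-2-yl]methanol
Conditions: Ti(OiPr)4, D-(−)-diethyl tartrate, t-BuOOH, 4 Å MS, CH2Cl2, −20 °C
Reagents that add atoms: tert-butyl hydroperoxide, CC(C)(C)OO
Why: Sharpless asymmetric epoxidation; the titanium–D-tartrate complex delivers oxygen to the alkene face that gives the 2R,3S epoxide, and the Z geometry fixes the cis relationship, so C5 and C6 are both set here under reagent control.

Step 3
Reactants: 3 [(2R,3S)-3-{[(4-methoxybenzyl)oxy]methyl}oxiran-2-yl]methanol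
Product: 4 (2S,3S)-3-{[(4-methoxybenzyl)oxy]methyl}oxirane-2-carbaldehyde
Conditions: Dess–Martin periodinane, NaHCO3, CH2Cl2, 0 °C → rt; used crude
Reagents that add atoms: none
Why: Dess–Martin oxidation; the buffered, non-basic medium should avoid epimerisation of the cis-epoxy aldehyde to the trans isomer.

Step 4
Reactants: 4 (2S,3S)-3-{[(4-methoxybenzyl)oxy]methyl}oxirane-2-carbaldehyde; 5 ethynyltrimethylsilane
Product: 6 1-[(2R,3S)-3-{[(4-methoxybenzyl)oxy]methyl}oxiran-2-yl]-3-(trimethylsilyl)prop-2-yn-1-ol (both carbinol epimers)
Conditions: 5, n-BuLi, THF, −78 °C; then 4, −78 °C; aq. NH4Cl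
Reagents that add atoms: none
Why: 1,2-addition of a lithium acetylide to an aldehyde; the carbinol configuration is irrelevant because this centre is oxidised in the next step.

Step 5
Reactants: 6 1-[(2R,3S)-3-{[(4-methoxybenzyl)oxy]methyl}oxiran-2-yl]-3-(trimethylsilyl)prop-2-yn-1-ol
Product: 7 1-[(2S,3S)-3-{[(4-methoxybenzyl)oxy]methyl}oxiran-2-yl]-3-(trimethylsilyl)prop-2-yn-1-one
Conditions: Dess–Martin periodinane, NaHCO3, CH2Cl2, 0 °C → rt
Reagents that add atoms: none
Why: Dess–Martin oxidation of a propargylic alcohol; the silyl cap removes the acidic acetylenic hydrogen and the Michael reactivity a terminal ynone would bring to the next step.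

Step 6
Reactants: 7 1-[(2S,3S)-3-{[(4-methoxybenzyl)oxy]methyl}oxiran-2-yl]-3-(trimethylsilyl)prop-2-yn-1-one; 8 ethynyltriisopropylsilane
Product: 9 (3S)-3-[(2S,3S)-3-{[(4-methoxybenzyl)oxy]methyl}oxiran-2-yl]-1-(triisopropylsilyl)-5-(trimethylsilyl)penta-1,4-diyn-3-ol
Conditions: 8, EtMgBr, THF, 0 °C → rt; then 7, CH2Cl2/Et2O, −78 → −40 °C; aq. NH4Cl
Reagents that add atoms: none
Why: Chelation-controlled (Cram chelate) addition of an alkynyl Grignard reagent to an α,β-epoxy ketone: magnesium bridges the ketone and oxirane oxygens and the acetylide attacks the carbonyl face on the side of the oxirane hydrogen, away from the other oxirane carbon. This sets C4 as 3S, the arrangement that later places the hydroxyl syn and the alkyne anti to the oxirane oxygen in ring A.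

Step 7
Reactants: 9 (3S)-3-[(2S,3S)-3-{[(4-methoxybenzyl)oxy]methyl}oxiran-2-yl]-1-(triisopropylsilyl)-5-(trimethylsilyl)penta-1,4-diyn-3-ol
Product: 10 TBS ether of 9, tert-butyl{[(3S)-3-[(2S,3S)-3-{[(4-methoxybenzyl)oxy]methyl}oxiran-2-yl]-1-(triisopropylsilyl)-5-(trimethylsilyl)penta-1,4-diyn-3-yl]oxy}dimethylsilane
Conditions: TBSOTf, 2,6-lutidine, CH2Cl2, −78 → 0 °C
Reagents that add atoms: tert-butyldimethylsilyl trifluoromethanesulfonate, CC(C)(C)[Si](C)(C)OS(=O)(=O)C(F)(F)F
Why: O-silylation of a tertiary propargylic alcohol with a silyl triflate and a hindered base. The oxygen must be capped because a free C4 alkoxide would lactonise onto C1 and consume organolithium later, and the bulky TBS group is chosen to slow silyl migration to C2 in the key step.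

Step 8
Reactants: 10 TBS ether of 9
Product: 11 tert-butyl{[(3R)-1-iodo-3-[(2S,3S)-3-{[(4-methoxybenzyl)oxy]methyl}oxiran-2-yl]-5-(triisopropylsilyl)penta-1,4-diyn-3-yl]oxy}dimethylsilane (same geometry at C4; the descriptor changes with the ranks)
Conditions: N-iodosuccinimide, AgNO3 (cat.), acetone, rt, dark
Reagents that add atoms: N-iodosuccinimide, O=C1CCC(=O)N1I
Why: Silver-catalysed iododesilylation of a trimethylsilylalkyne through the silver acetylide; the TIPS-alkyne is too hindered to react, which is what tells the two alkynes apart.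

Step 9
Reactants: 11 iodoalkyne
Product: 12 tert-butyl{[(1Z,3S)-1-iodo-3-[(2S,3S)-3-{[(4-methoxybenzyl)oxy]methyl}oxiran-2-yl]-5-(triisopropylsilyl)pent-1-en-4-yn-3-yl]oxy}dimethylsilane
Conditions: 2-nitrobenzenesulfonylhydrazide, Et3N, THF/i-PrOH, rt
Reagents that add atoms: none
Why: Diimide reduction; concerted syn transfer of two hydrogens to the iodoalkyne gives the Z-iodoalkene, the hindered silylalkyne is not reduced, and the metal-free conditions leave the C–I bond intact.

Step 10
Reactants: 12 Z-iodoalkene PMB ether
Product: 13 [(2S,3S)-3-[(1Z,3S)-3-(tert-butyldimethylsilyloxy)-1-iodo-5-(triisopropylsilyl)pent-1-en-4-yn-3-yl]oxiran-2-yl]methanol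
Conditions: DDQ, CH2Cl2/pH 7 buffer, 0 °C
Reagents that add atoms: none
Why: Oxidative cleavage of a PMB ether by DDQ (benzylic oxidation to the oxocarbenium ion and hydrolysis); it is orthogonal to both silyl groups, the alkenyl iodide and the oxirane.

Step 11
Reactants: 13 primary alcohol
Product: 14 (2R,3S)-3-[(1Z,3S)-3-(tert-butyldimethylsilyloxy)-1-iodo-5-(triisopropylsilyl)pent-1-en-4-yn-3-yl]oxirane-2-carboxylic acid
Conditions: TEMPO (cat.), PhI(OAc)2, MeCN/H2O, rt
Reagents that add atoms: water, O
Why: Oxoammonium (TEMPO) oxidation of a primary alcohol through the aldehyde hydrate to the acid; the reagent pair is chemoselective for the alcohol and leaves alkyne, iodoalkene and silyl ether alone.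

Step 12
Reactants: 14 glycidic acid; 15 N,O-dimethylhydroxylamine hydrochloride
Product: 16 (2R,3S)-3-[(1Z,3S)-3-(tert-butyldimethylsilyloxy)-1-iodo-5-(triisopropylsilyl)pent-1-en-4-yn-3-yl]-N-methoxy-N-methyloxirane-2-carboxamide
Conditions: EDC·HCl, HOBt, N-methylmorpholine, CH2Cl2, 0 °C → rt
Reagents that add atoms: none
Why: Carbodiimide coupling through the hydroxybenzotriazole active ester; the mild conditions should spare the glycidic acid from decarboxylation or epimerisation.

Step 13
Reactants: 16 Z-iodoalkenyl glycidic N-methoxy-N-methylamide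
Product: 19 (4S,5S,6R)-4-(tert-butyldimethylsilyloxy)-5,6-epoxy-4-[(triisopropylsilyl)ethynyl]cyclohex-2-en-1-one, via Z-alkenyllithium 17 (not isolated), via lithium hemiaminal alkoxide 18 (not isolated)
Conditions: t-BuLi (2.1 equiv), Et2O/pentane, −100 → −78 °C; AcOH in Et2O, then aq. NH4Cl, −78 °C → rt
Reagents that add atoms: none
Why: Parham-type cyclisation: t-BuLi exchanges the C2 iodide through an iodine ate complex, the second equivalent destroys the tert-butyl iodide so the exchange is irreversible, and the alkenyllithium 17 keeps its Z geometry at this temperature. 17 adds to the amide carbonyl C1 in a 6-exo-trig closure (the breaking C=O bond lies outside the new ring), for which the Z alkene and the cis-oxirane already hold C2 and C1 on the same side and within reach. The adduct 18 is held by lithium chelation between the alkoxide and the N-methoxy oxygen and should not collapse before protonation, so a second organolithium addition is excluded and the epoxy enone is never exposed to base; the cold acidic quench also keeps the released hydroxylamine protonated and away from the enone. No stereocentre is formed or touched: C4, C5 and C6 are spectators and C1 ends sp2. The step needs exchange before carbonyl attack, which −100 °C and the high rate of exchange at an sp2 C–I bond should secure. It also needs acylation before 1,4 O→C silyl migration, which the bulky TBS group on a tertiary oxygen and the ether/pentane medium should secure. The closest known reaction type is the Parham cyclisation of aryl- and alkenyllithiums onto N-methoxy-N-methylamides to give cyclic ketones.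

Step 14
Reactants: 19 epoxy enone
Product: 20 (4S,5S,6R)-4-(tert-butyldimethylsilyloxy)-5,6-epoxy-2-iodo-4-[(triisopropylsilyl)ethynyl]cyclohex-2-en-1-one
Conditions: I2, pyridine, CH2Cl2, 0 °C → rt
Reagents that add atoms: iodine, II
Why: Johnson α-iodination of an enone: pyridine adds conjugately at C3, the enolate is iodinated at C2 and pyridine is lost by E1cB elimination; there is only one enone, so the regiochemistry is inherent.

Step 15
Reactants: 21 cyclohexanecarbaldehyde; 22 triethyl (E)-4-phosphonobut-2-enoate
Product: 23 ethyl (2E,4E)-5-cyclohexylpenta-2,4-dienoate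
Conditions: LiHMDS, THF, −78 → 0 °C
Reagents that add atoms: none
Why: Vinylogous Horner–Wadsworth–Emmons olefination; the stabilised phosphonate anion forms the new alkene E and the existing E alkene is retained.

Step 16
Reactants: 23 ethyl (2E,4E)-5-cyclohexylpenta-2,4-dienoate
Product: 24 (2E,4E)-5-cyclohexylpenta-2,4-dienamide
Conditions: AlMe3, NH4Cl, toluene, 0 → 50 °C; aq. Rochelle salt
Reagents that add atoms: ammonium chloride, [NH4+].[Cl-]
Why: Weinreb aminolysis of an ester with an aluminium amide; it gives the primary amide directly by 1,2-attack without disturbing the diene.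

Step 17
Reactants: 20 2-iodo enone; 24 (2E,4E)-5-cyclohexylpenta-2,4-dienamide
Product: 25 (2E,4E)-N-[(4S,5S,6R)-4-(tert-butyldimethylsilyloxy)-5,6-epoxy-1-oxo-4-[(triisopropylsilyl)ethynyl]cyclohex-2-en-2-yl]-5-cyclohexylpenta-2,4-dienamide
Conditions: CuI (10 mol %), N,N'-dimethylethylenediamine (20 mol %), Cs2CO3, THF, 50 °C
Reagents that add atoms: none
Why: Copper-catalysed Goldberg-type amidation of an alkenyl iodide (Buchwald conditions); the electron-poor α-iodo enone is an activated partner, the alkene position is retained, and the silylated C4 oxygen and capped alkyne keep the substrate free of acidic or copper-binding sites.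

Step 18
Reactants: 25 bis-silylated enamide
Product: 26 (2E,4E)-5-cyclohexyl-N-[(4S,5S,6R)-5,6-epoxy-4-ethynyl-4-hydroxy-1-oxocyclohex-2-en-2-yl]penta-2,4-dienamide
Conditions: TBAF, AcOH (1:1), THF, 0 °C → rt
Reagents that add atoms: none
Why: Fluoride-induced cleavage of the O–Si and the C(sp)–Si bond in one operation; acetic acid buffers the alkoxide and acetylide that would otherwise attack the epoxyquinol.

Step 19
Reactants: 26 terminal alkyne
Product: 27 (2E,4E)-5-cyclohexyl-N-[(4S,5S,6R)-5,6-epoxy-4-hydroxy-1-oxo-4-[(E)-2-(tributylstannyl)ethenyl]cyclohex-2-en-2-yl]penta-2,4-dienamide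
Conditions: Bu3SnH (slow addition), PdCl2(PPh3)2 (3 mol %), THF, 0 °C
Reagents that add atoms: tributyltin hydride, CCCC[SnH](CCCC)CCCC
Why: Palladium-catalysed hydrostannation of a terminal alkyne; syn addition gives the E alkene and the quaternary propargylic carbon directs tin to the terminal carbon.

Step 20
Reactants: 28 glutaconaldehyde potassium salt
Product: 29 (2E,4E)-5-bromopenta-2,4-dienal
Conditions: PPh3, Br2, CH2Cl2, 0 °C; then 28, 0 °C → rt
Reagents that add atoms: bromine, BrBr
Why: Deoxybromination of the dienolate with dibromotriphenylphosphorane (O-phosphonium formation, then addition–elimination by bromide); the conjugated product settles as the E,E isomer.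

Step 21
Reactants: 29 (2E,4E)-5-bromopenta-2,4-dienal
Product: 30 (2E,4E)-5-bromopenta-2,4-dienoic acid
Conditions: NaClO2, NaH2PO4, 2-methylbut-2-ene, t-BuOH/H2O, 0 °C → rt
Reagents that add atoms: sodium chlorite, [Na+].[O-]Cl=O
Why: Pinnick oxidation; it is selective for the aldehyde and the alkene scavenger takes up hypochlorous acid before it can attack the bromodiene.

Step 22
Reactants: 31 cyclopentane-1,3-dione
Product: 32 2-(hydroxyimino)cyclopentane-1,3-dione
Conditions: NaNO2, aq. HCl, 0 °C
Reagents that add atoms: sodium nitrite, [Na+].[O-]N=O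
Why: C-nitrosation of the active methylene of a 1,3-dione by nitrous acid, followed by tautomerisation to the oxime.

Step 23
Reactants: 32 2-(hydroxyimino)cyclopentane-1,3-dione
Product: 33 2-amino-3-hydroxycyclopent-2-en-1-one hydrochloride
Conditions: H2 (1 atm), Pd/C, HCl, EtOH, rt
Reagents that add atoms: hydrogen chloride, Cl
Why: Catalytic hydrogenation of an α-oximino dione to the α-amino dione, trapped as the hydrochloride so that the amino ketone cannot self-condense; the product exists as the enol.

Step 24
Reactants: 30 (2E,4E)-5-bromopenta-2,4-dienoic acid; 33 2-amino-3-hydroxycyclopent-2-en-1-one hydrochloride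
Product: 35 (2E,4E)-5-bromo-N-(2-hydroxy-5-oxocyclopent-1-en-1-yl)penta-2,4-dienamide, via acid chloride 34 (not isolated)
Conditions: (COCl)2, DMF (cat.), CH2Cl2, 0 °C → rt, evaporate; then 33, N-methylmorpholine, THF, 0 °C → rt
Reagents that add atoms: none
Why: Acid chloride formation by Vilsmeier-type activation, then N-acylation of the weakly nucleophilic aminoenol; any O-acyl isomer is expected to rearrange to the amide by O→N acyl shift.

Step 25
Reactants: 27 alkenylstannane; 35 bromodienamide
Product: 36 target, (2E,4E)-5-cyclohexyl-N-[(4R,5S,6R)-5,6-epoxy-4-hydroxy-4-[(1E,3E,5E)-7-[(2-hydroxy-5-oxocyclopent-1-en-1-yl)amino]-7-oxohepta-1,3,5-trien-1-yl]-1-oxocyclohex-2-en-2-yl]penta-2,4-dienamide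
Conditions: Pd2(dba)3 (5 mol %), AsPh3 (20 mol %), DMF, rt, dark
Reagents that add atoms: none
Why: Stille cross-coupling of an alkenylstannane with an alkenyl bromide, with retention of both alkene geometries; the neutral, base-free conditions suit the free tertiary alcohol, the epoxy enone and the acidic enol of ring B.

## Compound list

1 | (Z)-but-2-ene-1,4-diol | OC/C=C\CO | starting material
2 | (Z)-4-[(4-methoxybenzyl)oxy]but-2-en-1-ol | OC/C=C\COCc1ccc(OC)cc1 | intermediate
3 | [(2R,3S)-3-{[(4-methoxybenzyl)oxy]methyl}oxiran-2-yl]methanol | OC[C@H]1O[C@H]1COCc1ccc(OC)cc1 | intermediate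
4 | (2S,3S)-3-{[(4-methoxybenzyl)oxy]methyl}oxirane-2-carbaldehyde | O=C[C@H]1O[C@H]1COCc1ccc(OC)cc1 | intermediate
5 | ethynyltrimethylsilane | C#C[Si](C)(C)C | starting material
6 | 1-[(2R,3S)-3-{[(4-methoxybenzyl)oxy]methyl}oxiran-2-yl]-3-(trimethylsilyl)prop-2-yn-1-ol, carbinol epimers | C[Si](C)(C)C#CC(O)[C@H]1O[C@H]1COCc1ccc(OC)cc1 | intermediate
7 | 1-[(2S,3S)-3-{[(4-methoxybenzyl)oxy]methyl}oxiran-2-yl]-3-(trimethylsilyl)prop-2-yn-1-one | C[Si](C)(C)C#CC(=O)[C@H]1O[C@H]1COCc1ccc(OC)cc1 | intermediate
8 | ethynyltriisopropylsilane | C#C[Si](C(C)C)(C(C)C)C(C)C | starting material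
9 | (3S)-3-[(2S,3S)-3-{[(4-methoxybenzyl)oxy]methyl}oxiran-2-yl]-1-(triisopropylsilyl)-5-(trimethylsilyl)penta-1,4-diyn-3-ol | C[Si](C)(C)C#C[C@](O)(C#C[Si](C(C)C)(C(C)C)C(C)C)[C@H]1O[C@H]1COCc1ccc(OC)cc1 | intermediate
10 | tert-butyl{[(3S)-3-[(2S,3S)-3-{[(4-methoxybenzyl)oxy]methyl}oxiran-2-yl]-1-(triisopropylsilyl)-5-(trimethylsilyl)penta-1,4-diyn-3-yl]oxy}dimethylsilane | C[Si](C)(C)C#C[C@](O[Si](C)(C)C(C)(C)C)(C#C[Si](C(C)C)(C(C)C)C(C)C)[C@H]1O[C@H]1COCc1ccc(OC)cc1 | intermediate
11 | tert-butyl{[(3R)-1-iodo-3-[(2S,3S)-3-{[(4-methoxybenzyl)oxy]methyl}oxiran-2-yl]-5-(triisopropylsilyl)penta-1,4-diyn-3-yl]oxy}dimethylsilane | IC#C[C@](O[Si](C)(C)C(C)(C)C)(C#C[Si](C(C)C)(C(C)C)C(C)C)[C@H]1O[C@H]1COCc1ccc(OC)cc1 | intermediate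
12 | tert-butyl{[(1Z,3S)-1-iodo-3-[(2S,3S)-3-{[(4-methoxybenzyl)oxy]methyl}oxiran-2-yl]-5-(triisopropylsilyl)pent-1-en-4-yn-3-yl]oxy}dimethylsilane | I/C=C\[C@](O[Si](C)(C)C(C)(C)C)(C#C[Si](C(C)C)(C(C)C)C(C)C)[C@H]1O[C@H]1COCc1ccc(OC)cc1 | intermediate
13 | [(2S,3S)-3-[(1Z,3S)-3-(tert-butyldimethylsilyloxy)-1-iodo-5-(triisopropylsilyl)pent-1-en-4-yn-3-yl]oxiran-2-yl]methanol | I/C=C\[C@](O[Si](C)(C)C(C)(C)C)(C#C[Si](C(C)C)(C(C)C)C(C)C)[C@H]1O[C@H]1CO | intermediate
14 | (2R,3S)-3-[(1Z,3S)-3-(tert-butyldimethylsilyloxy)-1-iodo-5-(triisopropylsilyl)pent-1-en-4-yn-3-yl]oxirane-2-carboxylic acid | I/C=C\[C@](O[Si](C)(C)C(C)(C)C)(C#C[Si](C(C)C)(C(C)C)C(C)C)[C@H]1O[C@H]1C(=O)O | intermediate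
15 | N,O-dimethylhydroxylamine hydrochloride | CNOC.Cl | starting material
16 | (2R,3S)-3-[(1Z,3S)-3-(tert-butyldimethylsilyloxy)-1-iodo-5-(triisopropylsilyl)pent-1-en-4-yn-3-yl]-N-methoxy-N-methyloxirane-2-carboxamide | I/C=C\[C@](O[Si](C)(C)C(C)(C)C)(C#C[Si](C(C)C)(C(C)C)C(C)C)[C@H]1O[C@H]1C(=O)N(C)OC | intermediate
17 | Z-alkenyllithium from iodine–lithium exchange of 16 (not isolated) | [Li]/C=C\[C@](O[Si](C)(C)C(C)(C)C)(C#C[Si](C(C)C)(C(C)C)C(C)C)[C@H]1O[C@H]1C(=O)N(C)OC | intermediate
18 | lithium alkoxide of the cyclic C1 N-methoxy-N-methyl hemiaminal, C1 epimers (not isolated) | [Li]OC1(N(C)OC)C=C[C@](O[Si](C)(C)C(C)(C)C)(C#C[Si](C(C)C)(C(C)C)C(C)C)[C@H]2O[C@H]21 | intermediate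
19 | (4S,5S,6R)-4-(tert-butyldimethylsilyloxy)-5,6-epoxy-4-[(triisopropylsilyl)ethynyl]cyclohex-2-en-1-one | O=C1C=C[C@](O[Si](C)(C)C(C)(C)C)(C#C[Si](C(C)C)(C(C)C)C(C)C)[C@H]2O[C@H]21 | intermediate
20 | (4S,5S,6R)-4-(tert-butyldimethylsilyloxy)-5,6-epoxy-2-iodo-4-[(triisopropylsilyl)ethynyl]cyclohex-2-en-1-one | O=C1C(I)=C[C@](O[Si](C)(C)C(C)(C)C)(C#C[Si](C(C)C)(C(C)C)C(C)C)[C@H]2O[C@H]21 | intermediate
21 | cyclohexanecarbaldehyde | O=CC1CCCCC1 | starting material
22 | triethyl (E)-4-phosphonobut-2-enoate | CCOC(=O)/C=C/CP(=O)(OCC)OCC | starting material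
23 | ethyl (2E,4E)-5-cyclohexylpenta-2,4-dienoate | CCOC(=O)/C=C/C=C/C1CCCCC1 | intermediate
24 | (2E,4E)-5-cyclohexylpenta-2,4-dienamide | NC(=O)/C=C/C=C/C1CCCCC1 | intermediate
25 | (2E,4E)-N-[(4S,5S,6R)-4-(tert-butyldimethylsilyloxy)-5,6-epoxy-1-oxo-4-[(triisopropylsilyl)ethynyl]cyclohex-2-en-2-yl]-5-cyclohexylpenta-2,4-dienamide | O=C(/C=C/C=C/C1CCCCC1)NC1=C[C@](O[Si](C)(C)C(C)(C)C)(C#C[Si](C(C)C)(C(C)C)C(C)C)[C@H]2O[C@H]2C1=O | intermediate
26 | (2E,4E)-5-cyclohexyl-N-[(4S,5S,6R)-5,6-epoxy-4-ethynyl-4-hydroxy-1-oxocyclohex-2-en-2-yl]penta-2,4-dienamide | O=C(/C=C/C=C/C1CCCCC1)NC1=C[C@](O)(C#C)[C@H]2O[C@H]2C1=O | intermediate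
27 | (2E,4E)-5-cyclohexyl-N-[(4S,5S,6R)-5,6-epoxy-4-hydroxy-1-oxo-4-[(E)-2-(tributylstannyl)ethenyl]cyclohex-2-en-2-yl]penta-2,4-dienamide | O=C(/C=C/C=C/C1CCCCC1)NC1=C[C@](O)(/C=C/[Sn](CCCC)(CCCC)CCCC)[C@H]2O[C@H]2C1=O | intermediate
28 | glutaconaldehyde potassium salt, potassium (1E,3E)-5-oxopenta-1,3-dien-1-olate | [K+].[O-]/C=C/C=C/C=O | starting material
29 | (2E,4E)-5-bromopenta-2,4-dienal | O=C/C=C/C=C/Br | intermediate
30 | (2E,4E)-5-bromopenta-2,4-dienoic acid | OC(=O)/C=C/C=C/Br | intermediate
31 | cyclopentane-1,3-dione | O=C1CCC(=O)C1 | starting material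
32 | 2-(hydroxyimino)cyclopentane-1,3-dione | ON=C1C(=O)CCC1=O | intermediate
33 | 2-amino-3-hydroxycyclopent-2-en-1-one hydrochloride | NC1=C(O)CCC1=O.Cl | intermediate
34 | (2E,4E)-5-bromopenta-2,4-dienoyl chloride (not isolated) | O=C(Cl)/C=C/C=C/Br | intermediate
35 | (2E,4E)-5-bromo-N-(2-hydroxy-5-oxocyclopent-1-en-1-yl)penta-2,4-dienamide | O=C(/C=C/C=C/Br)NC1=C(O)CCC1=O | intermediate
36 | (2E,4E)-5-cyclohexyl-N-[(4R,5S,6R)-5,6-epoxy-4-hydroxy-4-[(1E,3E,5E)-7-[(2-hydroxy-5-oxocyclopent-1-en-1-yl)amino]-7-oxohepta-1,3,5-trien-1-yl]-1-oxocyclohex-2-en-2-yl]penta-2,4-dienamide | O=C(/C=C/C=C/C1CCCCC1)NC1=C[C@](O)(/C=C/C=C/C=C/C(=O)NC2=C(O)CCC2=O)[C@H]2O[C@H]2C1=O | target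

## Step count and least certain steps

Total: 25 steps. Longest linear sequence: 18 steps (steps 1–14, 17–19 and 25). The upper amide (steps 15–16) and the lower bromodienamide (steps 20–24) are side branches.

**Step 13 (key step).** The alkenyllithium may be diverted before it acylates C1: by 1,4 migration of the silyl group from the C4 oxygen to C2, by protonation, or because t-BuLi attacks the amide or fragments its N–O bond before exchange is complete. All of these compete because the anion is generated next to a silyl ether and an electrophilic amide in the same molecule. Fallback: the same C1–C2 bond is made by a Nozaki–Hiyama–Kishi reaction, which needs no carbanion. It sets out from 13: Dess–Martin oxidation gives the (2R,3S)-epoxy aldehyde F1. CrCl2 with catalytic NiCl2 in DMSO/THF closes the ring to the cyclic allylic alcohol F2 (C1 epimers). A second Dess–Martin oxidation returns to the route at 19, in the same number of steps as 11–13.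

**Step 6.** Poor or inverted facial selectivity at the ketone would give the C4 epimer. The oxirane oxygen is a weak donor, the PMB ether oxygen offers a competing chelate, and the two alkynyl groups differ too little in size to help. Fallback: the order in which the two alkynes are introduced is reversed, so that whichever face the substrate prefers leads to the same compound. It sets out from 4: lithiated 8 gives the TIPS-propargylic alcohol F3, Dess–Martin oxidation gives the TIPS-ynone F4, and addition of lithiated 5 under the regime (chelating magnesium in CH2Cl2, or non-chelating lithium in THF) that shows the clearer bias returns to the route at 9.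

**Step 17.** Base- or amine-induced degradation of the iodo epoxy enone may outrun the C–N coupling (oxirane opening, conjugate addition of the diamine ligand, dehalogenation). The reaction needs carbonate and warmth on a doubly electrophilic ring. Fallback: nitrogen is introduced as azide at room temperature and acylated afterwards. It sets out from 20: NaN3 with CuI, sodium ascorbate and N,N'-dimethylethylenediamine in EtOH/H2O gives the 2-azido enone F5, and Staudinger reduction (PMe3, THF/H2O) gives the 2-amino enone F6. In parallel, 23 is saponified (LiOH) to the dienoic acid F7 and converted with oxalyl chloride to the acid chloride F8. Acylation of F6 with F8 (pyridine, CH2Cl2, 0 °C) returns to the route at 25.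

**Step 19.** Tin may add to the internal alkyne carbon, and the palladium hydride or the stannane may reduce the enone or the epoxy ketone, since three reducible π-systems are present. Fallback: silicon replaces tin. It sets out from 26: platinum-catalysed hydrosilylation (Pt(dvds), t-Bu3P, benzyldimethylsilane, THF) gives the (E)-alkenylsilane F9. Fluoride-promoted Hiyama coupling of F9 with 35 (TBAF, Pd2(dba)3, THF, rt) returns to the route at 36.

## Further compounds

F1 | step 13 | (2R,3S)-3-[(1Z,3S)-3-(tert-butyldimethylsilyloxy)-1-iodo-5-(triisopropylsilyl)pent-1-en-4-yn-3-yl]oxirane-2-carbaldehyde | I/C=C\[C@](O[Si](C)(C)C(C)(C)C)(C#C[Si](C(C)C)(C(C)C)C(C)C)[C@H]1O[C@H]1C=O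
F2 | step 13 | 4-(tert-butyldimethylsilyloxy)-5,6-epoxy-4-[(triisopropylsilyl)ethynyl]cyclohex-2-en-1-ol, C4, C5, C6 as in 19, C1 epimers | OC1C=C[C@](O[Si](C)(C)C(C)(C)C)(C#C[Si](C(C)C)(C(C)C)C(C)C)[C@H]2O[C@H]21
F3 | step 6 | 1-[(2R,3S)-3-{[(4-methoxybenzyl)oxy]methyl}oxiran-2-yl]-3-(triisopropylsilyl)prop-2-yn-1-ol, carbinol epimers | CC(C)[Si](C#CC(O)[C@H]1O[C@H]1COCc1ccc(OC)cc1)(C(C)C)C(C)C
F4 | step 6 | 1-[(2S,3S)-3-{[(4-methoxybenzyl)oxy]methyl}oxiran-2-yl]-3-(triisopropylsilyl)prop-2-yn-1-one | CC(C)[Si](C#CC(=O)[C@H]1O[C@H]1COCc1ccc(OC)cc1)(C(C)C)C(C)C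
F5 | step 17 | (4S,5S,6R)-2-azido-4-(tert-butyldimethylsilyloxy)-5,6-epoxy-4-[(triisopropylsilyl)ethynyl]cyclohex-2-en-1-one | [N-]=[N+]=NC1=C[C@](O[Si](C)(C)C(C)(C)C)(C#C[Si](C(C)C)(C(C)C)C(C)C)[C@H]2O[C@H]2C1=O
F6 | step 17 | (4S,5S,6R)-2-amino-4-(tert-butyldimethylsilyloxy)-5,6-epoxy-4-[(triisopropylsilyl)ethynyl]cyclohex-2-en-1-one | NC1=C[C@](O[Si](C)(C)C(C)(C)C)(C#C[Si](C(C)C)(C(C)C)C(C)C)[C@H]2O[C@H]2C1=O
F7 | step 17 | (2E,4E)-5-cyclohexylpenta-2,4-dienoic acid | OC(=O)/C=C/C=C/C1CCCCC1
F8 | step 17 | (2E,4E)-5-cyclohexylpenta-2,4-dienoyl chloride | O=C(Cl)/C=C/C=C/C1CCCCC1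
F9 | step 19 | (2E,4E)-N-[(4S,5S,6R)-4-[(E)-2-(benzyldimethylsilyl)ethenyl]-5,6-epoxy-4-hydroxy-1-oxocyclohex-2-en-2-yl]-5-cyclohexylpenta-2,4-dienamide | O=C(/C=C/C=C/C1CCCCC1)NC1=C[C@](O)(/C=C/[Si](C)(C)Cc3ccccc3)[C@H]2O[C@H]2C1=O
A1 | alternative 1 | (2E,4E)-N-(2-hydroxy-5-oxocyclopent-1-en-1-yl)-5-(tributylstannyl)penta-2,4-dienamide | O=C(/C=C/C=C/[Sn](CCCC)(CCCC)CCCC)NC1=C(O)CCC1=O
A2 | alternative 1 | methyl 4-oxo-5-[(2E,4E)-5-(tributylstannyl)penta-2,4-dienamido]pentanoate | COC(=O)CCC(=O)CNC(=O)/C=C/C=C/[Sn](CCCC)(CCCC)CCCC
A3 | alternative 1 | (2E,4E)-5-cyclohexyl-N-[5,6-epoxy-4-hydroxy-4-[(E)-2-iodoethenyl]-1-oxocyclohex-2-en-2-yl]penta-2,4-dienamide, ring configuration as in 27 | O=C(/C=C/C=C/C1CCCCC1)NC1=C[C@](O)(/C=C/I)[C@H]2O[C@H]2C1=O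
A4 | alternative 2 | syn-3,4:5,6-bis-epoxide of the C1 tert-butyldimethylsilyl ether of 4-[(triisopropylsilyl)ethynyl]cyclohexan-1-ol, both oxiranes anti to the silyloxy group | CC(C)(C)[Si](C)(C)O[C@@H]1C[C@H]2O[C@@]2(C#C[Si](C(C)C)(C(C)C)C(C)C)[C@H]2O[C@H]21
A5 | alternative 2 | tert-butyldimethyl{[4-[(triisopropylsilyl)ethynyl]cyclohexa-3,5-dien-1-yl]oxy}silane, C1 configured as in A4 | CC(C)(C)[Si](C)(C)O[C@@H]1CC=C(C#C[Si](C(C)C)(C(C)C)C(C)C)C=C1
A6 | alternative 3 | (4S,5S,6R)-5,6-epoxy-4-hydroxy-4-[(triisopropylsilyl)ethynyl]cyclohex-2-en-1-one | O=C1C=C[C@](O)(C#C[Si](C(C)C)(C(C)C)C(C)C)[C@H]2O[C@H]21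
A7 | alternative 3 | 4-hydroxy-4-[(triisopropylsilyl)ethynyl]cyclohexa-2,5-dien-1-one | O=C1C=CC(O)(C#C[Si](C(C)C)(C(C)C)C(C)C)C=C1
A8 | alternative 3 | p-benzoquinone | O=C1C=CC(=O)C=C1
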